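**Retrosynthetic overview**
1. Epischisandrone 16 ⇐ benzyl ether 15 ⇐ dithioketal 14: the C1 ketone is carried as a 1,3-dithiane and the phenol as a benzyl ether.
2. The two methyl groups of 14 ⇐ trans-fused γ-lactone acetal 11: lactone C=O becomes the C3 methyl and the acetal carbon becomes the C2 methyl, via diol 12 and bis-mesylate 13.
3. Ring B (the only carbocycle built) ⇐ C4–C4a intramolecular Friedel–Crafts alkylation of benzylic alcohol 10.
4. 10 ⇐ key Michael addition of lithiated aryl dithiane 8 (ring A + C1) to chiral butenolide 4 (forms C1–C2), with the enolate trapped by veratraldehyde 7 in an aldol reaction (forms C3–C4).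
5. Ring order: auxiliary butenolide ring (steps 1–2), dithiane (step 3), ring B (step 5); the lactone ring is then opened (step 6) and the dithiane removed (step 9).

Assumption: (+)-menthol (recovered in step 6) is taken as an affordable commercial auxiliary; locants C1–C4 follow the tetralone (C1 = C=O, C4 = CH–aryl).

**Step 1**
Reactants: 1 furfural (furan-2-carbaldehyde)
Product: 2 5-hydroxyfuran-2(5H)-one (racemic)
Conditions: O2, hν (visible), methylene blue (C16H18ClN3S, cat.), MeOH, 20 °C
Reagents that add atoms: dioxygen O=O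
Why: Schenck-type singlet-oxygen [4+2] photooxygenation of the furan gives an endoperoxide that methanol fragments, expelling the formyl carbon as methyl formate.

**Step 2**
Reactants: 2 5-hydroxyfuran-2(5H)-one; 3 (+)-menthol [(1S,2R,5S)-2-isopropyl-5-methylcyclohexan-1-ol]
Product: 4 (5S)-5-[(1S,2R,5S)-menthyloxy]furan-2(5H)-one
Conditions: p-TsOH·H2O (cat.), toluene, reflux, Dean–Stark; crystallisation from petroleum ether, mother liquor re-equilibrated with the acid and recrystallised
Reagents that add atoms: none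
Why: Acid-catalysed acetalisation of the cyclic hemiacylal, in which the C5 epimers interconvert and the less soluble (5S) diastereomer crystallises (crystallisation-induced diastereomer enrichment), fixing the centre that controls all later ones.

**Step 3**
Reactants: 5 3-(benzyloxy)-4-methoxybenzaldehyde (O-benzylisovanillin)
Product: 6 2-[3-(benzyloxy)-4-methoxyphenyl]-1,3-dithiane
Conditions: HS(CH2)3SH, BF3·OEt2 (0.3 equiv), CH2Cl2, 0 °C to rt
Reagents that add atoms: propane-1,3-dithiol SCCCS
Why: Lewis-acid-catalysed dithioacetalisation turns the aldehyde into a Corey–Seebach acyl-anion equivalent that later also protects the ketone.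

**Step 4**
Reactants: 6 2-[3-(benzyloxy)-4-methoxyphenyl]-1,3-dithiane; 4 (5S)-5-(d-menthyloxy)furan-2(5H)-one; 7 veratraldehyde (3,4-dimethoxybenzaldehyde)
Product: 10 (3R,4S,5S)-3-[(3,4-dimethoxyphenyl)(hydroxy)methyl]-4-(2-aryl-1,3-dithian-2-yl)-5-(d-menthyloxy)dihydrofuran-2(3H)-one (carbinol epimer mixture), via 2-lithio-2-aryl-1,3-dithiane 8 (not isolated), via lithium lactone enolate 9 (not isolated)
Conditions: n-BuLi (1.05 equiv), THF, −78 to −25 °C; then 4, −78 °C; then 7, −78 °C; AcOH quench at −78 °C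
Reagents that add atoms: none
Why: Corey–Seebach lithiation, then Michael addition of the dithianyl anion to the butenolide anti to the menthyloxy group (sets C2), then aldol addition of the lactone enolate to the aldehyde anti to the bulky dithianyl group (sets C3); the carbinol centre is erased in step 5.

**Step 5**
Reactants: 10 aldol adduct lactone
Product: 11 trans-fused aryltetralin lactone acetal (tetralin 2S,3S,4R; acetal S) with C1 spiro-1,3-dithiane
Conditions: CF3CO2H (10 equiv), CH2Cl2, 0 °C to rt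
Reagents that add atoms: none
Why: Ionisation to the dimethoxybenzyl cation and intramolecular Friedel–Crafts alkylation para to the benzyloxy group closes ring B with the aryl group pseudo-equatorial and trans to the C3 substituent (sets C4), as in the podorhizol to isodeoxypodophyllotoxin cyclisation.

**Step 6**
Reactants: 11 aryltetralin lactone acetal
Product: 12 [(2S,3S,4R)-7-(benzyloxy)-4-(3,4-dimethoxyphenyl)-6-methoxy-3,4-dihydro-2H-spiro[naphthalene-1,2'-[1,3]dithiane]-2,3-diyl]dimethanol
Conditions: LiAlH4 (4 equiv), THF, 0 °C to reflux; H2O/NaOH work-up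
Reagents that add atoms: none
Why: Hydride reduction of the lactone acetal (the released hemiacetal collapses to an aldehyde and is reduced further) gives the trans diol and frees the auxiliary without touching the stereocentres, dithiane or benzyl ether.

**Step 7**
Reactants: 12 trans diol
Product: 13 bis(methanesulfonate) of 12 (2S,3S,4R)
Conditions: MsCl (3 equiv), Et3N (4 equiv), CH2Cl2, 0 °C, used at once
Reagents that add atoms: methanesulfonyl chloride CS(=O)(=O)Cl
Why: Sulfonylation of both primary alcohols at 0 °C is faster than cyclisation to a tetrahydrofuran and involves no stereocentre.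

**Step 8**
Reactants: 13 bis(methanesulfonate)
Product: 14 (2R,3S,4R)-7-(benzyloxy)-4-(3,4-dimethoxyphenyl)-6-methoxy-2,3-dimethyl-3,4-dihydro-2H-spiro[naphthalene-1,2'-[1,3]dithiane]
Conditions: LiBHEt3 (1 M in THF, 6 equiv), THF, 0 °C to reflux
Reagents that add atoms: none
Why: SN2 hydride displacement of the primary sulfonates by the highly nucleophilic LiBHEt3 turns both CH2OMs groups into methyl groups while the dithiane shields C1 from reduction.

**Step 9**
Reactants: 14 dimethyl dithioketal
Product: 15 (2R,3S,4R)-7-(benzyloxy)-4-(3,4-dimethoxyphenyl)-6-methoxy-2,3-dimethyl-3,4-dihydronaphthalen-1(2H)-one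
Conditions: HgO (2 equiv), BF3·OEt2 (promoter), THF/H2O (85:15), rt
Reagents that add atoms: water O
Why: Thiophilic HgO/BF3-promoted hydrolysis of the dithioacetal unmasks the C1 ketone, and C2 already holds the expected thermodynamically preferred trans (all-equatorial) configuration, so no epimerisation is expected.

**Step 10**
Reactants: 15 O-benzyl epischisandrone
Product: 16 epischisandrone
Conditions: H2 (1 atm), Pd/C (10%), EtOAc/MeOH, rt, monitored and stopped at full conversion
Reagents that add atoms: none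
Why: Heterogeneous catalytic hydrogenolysis cleaves the benzyl aryl ether much faster than the electron-rich aryl ketone is reduced.

**Compound list**
1 | furfural (furan-2-carbaldehyde) | O=Cc1ccco1 | starting material
2 | 5-hydroxyfuran-2(5H)-one (racemic) | O=C1C=CC(O)O1 | intermediate
3 | (+)-menthol, (1S,2R,5S)-2-isopropyl-5-methylcyclohexan-1-ol | CC(C)[C@H]1CC[C@H](C)C[C@@H]1O | starting material
4 | (5S)-5-{[(1S,2R,5S)-2-isopropyl-5-methylcyclohexyl]oxy}furan-2(5H)-one | O=C1C=C[C@@H](O[C@H]2C[C@@H](C)CC[C@@H]2C(C)C)O1 | intermediate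
5 | 3-(benzyloxy)-4-methoxybenzaldehyde | COc1ccc(C=O)cc1OCc2ccccc2 | starting material
6 | 2-[3-(benzyloxy)-4-methoxyphenyl]-1,3-dithiane | COc1ccc(cc1OCc2ccccc2)C3SCCCS3 | intermediate
7 | veratraldehyde (3,4-dimethoxybenzaldehyde) | COc1ccc(C=O)cc1OC | starting material
8 | 2-lithio-2-[3-(benzyloxy)-4-methoxyphenyl]-1,3-dithiane | COc1ccc(cc1OCc2ccccc2)C3([Li])SCCCS3 | intermediate (not isolated)
9 | lithium (4S,5S)-4-{2-[3-(benzyloxy)-4-methoxyphenyl]-1,3-dithian-2-yl}-5-(d-menthyloxy)-4,5-dihydrofuran-2-olate | [Li]OC1=C[C@H](C3(SCCCS3)c4ccc(OC)c(OCc5ccccc5)c4)[C@@H](O[C@H]6C[C@@H](C)CC[C@@H]6C(C)C)O1 | intermediate (not isolated)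
10 | (3R,4S,5S)-4-{2-[3-(benzyloxy)-4-methoxyphenyl]-1,3-dithian-2-yl}-3-[(3,4-dimethoxyphenyl)(hydroxy)methyl]-5-{[(1S,2R,5S)-2-isopropyl-5-methylcyclohexyl]oxy}dihydrofuran-2(3H)-one, carbinol epimers | O=C1O[C@H](O[C@H]2C[C@@H](C)CC[C@@H]2C(C)C)[C@@H](C3(SCCCS3)c4ccc(OC)c(OCc5ccccc5)c4)[C@@H]1C(O)c6ccc(OC)c(OC)c6 | intermediate
11 | 7-(benzyloxy)-4-(3,4-dimethoxyphenyl)-6-methoxy-3,4-dihydro-2H-spiro[naphthalene-1,2'-[1,3]dithiane] with a trans-fused γ-lactone across C2–C3 (lactone C=O on C3, O-(1S,2R,5S)-menthyl acetal carbon on C2); tetralin (2S,3S,4R), acetal carbon S | COc1cc2c(cc1OCc3ccccc3)C5(SCCCS5)[C@@H]6[C@@H](O[C@H]7C[C@@H](C)CC[C@@H]7C(C)C)OC(=O)[C@H]6[C@@H]2c4ccc(OC)c(OC)c4 | intermediate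
12 | [(2S,3S,4R)-7-(benzyloxy)-4-(3,4-dimethoxyphenyl)-6-methoxy-3,4-dihydro-2H-spiro[naphthalene-1,2'-[1,3]dithiane]-2,3-diyl]dimethanol | COc1cc2c(cc1OCc3ccccc3)C5(SCCCS5)[C@H](CO)[C@@H](CO)[C@@H]2c4ccc(OC)c(OC)c4 | intermediate
13 | bis(methanesulfonate) of 12, (2S,3S,4R) | COc1cc2c(cc1OCc3ccccc3)C5(SCCCS5)[C@H](COS(C)(=O)=O)[C@@H](COS(C)(=O)=O)[C@@H]2c4ccc(OC)c(OC)c4 | intermediate
14 | (2R,3S,4R)-7-(benzyloxy)-4-(3,4-dimethoxyphenyl)-6-methoxy-2,3-dimethyl-3,4-dihydro-2H-spiro[naphthalene-1,2'-[1,3]dithiane] | COc1cc2c(cc1OCc3ccccc3)C5(SCCCS5)[C@H](C)[C@@H](C)[C@@H]2c4ccc(OC)c(OC)c4 | intermediate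
15 | (2R,3S,4R)-7-(benzyloxy)-4-(3,4-dimethoxyphenyl)-6-methoxy-2,3-dimethyl-3,4-dihydronaphthalen-1(2H)-one | COc1cc2c(cc1OCc3ccccc3)C(=O)[C@H](C)[C@@H](C)[C@@H]2c4ccc(OC)c(OC)c4 | intermediate
16 | epischisandrone, (2R,3S,4R)-4-(3,4-dimethoxyphenyl)-7-hydroxy-6-methoxy-2,3-dimethyl-3,4-dihydronaphthalen-1(2H)-one | COc1cc2c(cc1O)C(=O)[C@H](C)[C@@H](C)[C@@H]2c1ccc(OC)c(OC)c1 | target

**Totals**
Total step count: 10. Longest linear sequence: 9 steps (furfural 1 to 16 through steps 1, 2, 4–10).

**Steps most likely to fail, with fallbacks**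

Step 4 (one-pot three-component Michael/aldol; the risks are incomplete enolate trapping and retro-aldol). The fallback sets out from 6 and 4 and comes back at 10. Compound 6 is lithiated and added to 4 as before, but enolate 9 is protonated with AcOH at −78 °C. This gives the Michael adduct (4S,5S)-4-(2-aryl-1,3-dithian-2-yl)-5-(d-menthyloxy)dihydrofuran-2(3H)-one F1, which is isolated and purified. F1 is then re-enolised with LiN(iPr)2 in THF at −78 °C, transmetalated with ZnCl2, and treated with 7 in a separate directed aldol to give 10.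

Step 5 (cyclisation on the strained lactone acetal; the risks are dehydration to the benzylidene lactone and acetal loss). The fallback sets out from 10 and comes back at 12. Compound 10 is first reduced with LiAlH4 in THF to the open-chain triol (2S,3S)-2-(2-aryl-1,3-dithian-2-yl)-3-[(3,4-dimethoxyphenyl)(hydroxy)methyl]butane-1,4-diol F2. F2 is then treated with BF3·OEt2 in CH2Cl2 at 0 °C. The benzylic cation is trapped reversibly as a 2-aryltetrahydrofuran and drains into the irreversible Friedel–Crafts product (a lariciresinol to isolariciresinol type rearrangement), giving diol 12 directly.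

Step 8 (hydride displacement at two β-branched primary mesylates; the risks are S–O cleavage back to the alcohol and slow substitution). The fallback sets out from 13 and comes back at 14. Compound 13 is heated with sodium iodide (NaI) in butanone (Finkelstein exchange) to give the diiodide (2R,3S,4R)-2,3-bis(iodomethyl) analogue of 12 F3. F3 is reduced by a radical chain with Bu3SnH and 2,2'-azobis(2-methylpropionitrile) (AIBN) in toluene at 80 °C to give 14.

**Further compounds**
F1 | step 4 | (4S,5S)-4-{2-[3-(benzyloxy)-4-methoxyphenyl]-1,3-dithian-2-yl}-5-{[(1S,2R,5S)-2-isopropyl-5-methylcyclohexyl]oxy}dihydrofuran-2(3H)-one | O=C1O[C@H](O[C@H]2C[C@@H](C)CC[C@@H]2C(C)C)[C@@H](C3(SCCCS3)c4ccc(OC)c(OCc5ccccc5)c4)C1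
F2 | step 5 | (2S,3S)-2-{2-[3-(benzyloxy)-4-methoxyphenyl]-1,3-dithian-2-yl}-3-[(3,4-dimethoxyphenyl)(hydroxy)methyl]butane-1,4-diol, carbinol epimers | OC[C@@H](C3(SCCCS3)c4ccc(OC)c(OCc5ccccc5)c4)[C@@H](CO)C(O)c6ccc(OC)c(OC)c6
F3 | step 8 | (2R,3S,4R)-7-(benzyloxy)-4-(3,4-dimethoxyphenyl)-2,3-bis(iodomethyl)-6-methoxy-3,4-dihydro-2H-spiro[naphthalene-1,2'-[1,3]dithiane] | COc1cc2c(cc1OCc3ccccc3)C5(SCCCS5)[C@H](CI)[C@@H](CI)[C@@H]2c4ccc(OC)c(OC)c4
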